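**Remark (assumption):** the SMILES is read as (5S)-7-(3,4-dihydroxyphenyl)-5-hydroxy-1-(4-hydroxy-3-methoxyphenyl)heptan-3-one, with the chain numbered C1 (guaiacyl CH2) to C7 (catechol CH2). Compounds 1, 5 and 7 are taken as purchasable.

**Plan**
1. Hardest feature: one carbinol (C5) in a β-hydroxy ketone whose two arylethyl arms are almost identical, so C3 (C=O) and C5 (CHOH) must be told apart by construction, not by a selective redox or enolate step.
2. Enabling feature: C4H2–C5H(OH)–C6H2 is a 2-hydroxypropane-1,3-diyl unit, the skeleton of epichlorohydrin, bounded by a carbonyl carbon (C3, acyl anion as 1,3-dithiane) and a benzylic carbon (C7, benzyl anion); both arene rings are spectators.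
3. Retrosynthesis: cut C3–C4 and C6–C7, then C1–aryl for the dithiane arm; no C4–C5 aldol bond is made.
4. Forward: Heck arylation of allyl alcohol gives the C1–C3 aldehyde, then its dithiane; a one-flask union of lithiodithiane, (R)-epichlorohydrin and a benzylic Grignard joins C3–C4 first and C6–C7 second; unmasking and hydrogenolysis finish.
5. Stereochemistry: C5 is C2 of (R)-epichlorohydrin; none of its bonds is broken, so (R)-linchpin becomes (S)-carbinol by CIP ranking only.

Key step: step 4

**Route**

Step 1
Reactants: 1 1-(benzyloxy)-4-bromo-2-methoxybenzene; 2 prop-2-en-1-ol (allyl alcohol)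
Product: 3 3-[4-(benzyloxy)-3-methoxyphenyl]propanal
Conditions: Pd(OAc)2 (2 mol %), Bu4NBr (1 equiv), NaHCO3 (2 equiv), DMF, 100 °C
Reagents that add atoms: none
Why: Mizoroki–Heck arylation of an allylic alcohol under phosphine-free phase-transfer conditions, in which aryl–Pd adds to the terminal alkene carbon and β-hydride elimination towards the carbinol carbon gives an enol that tautomerises to the saturated aldehyde, as in known preparations of 3-arylpropanals from electron-rich aryl bromides; the benzyl ether is inert and no stereocentre forms.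

Step 2
Reactants: 3 3-[4-(benzyloxy)-3-methoxyphenyl]propanal
Product: 4 2-{2-[4-(benzyloxy)-3-methoxyphenyl]ethyl}-1,3-dithiane
Conditions: propane-1,3-dithiol (1.1 equiv), BF3·OEt2 (0.2 equiv), CH2Cl2, 0 °C
Reagents that add atoms: propane-1,3-dithiol, SCCCS
Why: Lewis-acid-catalysed dithioacetalisation of an aldehyde, which converts C3 into an acyl-anion precursor; with catalytic BF3 at 0 °C the aryl benzyl and methyl ethers should survive, and no stereocentre forms.

Step 3
Reactants: 5 1,2-bis(benzyloxy)-4-(chloromethyl)benzene
Product: 6 [3,4-bis(benzyloxy)benzyl]magnesium chloride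
Conditions: Mg turnings (3 equiv, I2-activated), THF, 0 °C, slow addition of 5 over 3 h; solution titrated and used at once
Reagents that add atoms: magnesium, [Mg]
Why: Grignard formation by magnesium insertion into the benzylic C–Cl bond, where high dilution, low temperature and excess metal should suppress Wurtz homocoupling as for other alkoxybenzylmagnesium chlorides; the benzyl ethers are inert.

Step 4
Reactants: 4 2-{2-[4-(benzyloxy)-3-methoxyphenyl]ethyl}-1,3-dithiane; 7 (R)-epichlorohydrin [(2R)-2-(chloromethyl)oxirane]; 6 [3,4-bis(benzyloxy)benzyl]magnesium chloride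
Product: 11 (2S)-4-[3,4-bis(benzyloxy)phenyl]-1-(2-{2-[4-(benzyloxy)-3-methoxyphenyl]ethyl}-1,3-dithian-2-yl)butan-2-ol, via lithiated dithiane 8 (not isolated), via chlorohydrin alkoxide 9 (not isolated), via epoxide 10 (not isolated)
Conditions: 4, n-BuLi (1.0 equiv), THF, −30 °C, 2 h; 7 (1.0 equiv), −78 → 0 °C, then 23 °C; CuI (10 mol %), 6 (1.4 equiv), −40 → 0 °C; aq NH4Cl
Reagents that add atoms: none
Why: The C2-lithiated dithiane 8, an acyl-anion equivalent for C3, opens the oxirane of 7 by SN2 attack at its unsubstituted CH2 (the future C4), the lithium alkoxide 9 then expels chloride in an intramolecular Williamson reaction to give the transposed terminal epoxide 10, and copper-catalysed attack of the benzylic Grignard 6 at the new oxirane CH2 (C6) installs C7 and the second arm. The closest known reaction types are one-flask linchpin couplings of 2-lithio-1,3-dithianes with epichlorohydrin and Cu(I)-catalysed Grignard opening of monosubstituted epoxides. The only ring closed is the transient oxirane of 10, formed by 3-exo-tet closure and opened again in the same flask. No stereocentre is created: C5 is C2 of 7, none of its four bonds is made or broken, and the change from (R) in 7, 9 and 10 to (S) in 11 reflects only the changed CIP ranking of the two flanking methylenes. The step needs attack of 8 at the oxirane CH2 and not at C–Cl (direct displacement would give the enantiomeric epoxide) and terminal opening of 10; the first should be secured by the much higher SN2 reactivity of the strained, lithium-activated oxirane towards the soft carbanion at −78 °C compared with a primary chloride, the second by the steric bias of a monosubstituted epoxide under copper catalysis. The order of addition alone decides that C3 becomes the masked carbonyl and C5 the carbinol, which no redox reagent could decide on a finished chain.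

Step 5
Reactants: 11 (2S)-4-[3,4-bis(benzyloxy)phenyl]-1-(2-{2-[4-(benzyloxy)-3-methoxyphenyl]ethyl}-1,3-dithian-2-yl)butan-2-ol
Product: 12 (5S)-7-[3,4-bis(benzyloxy)phenyl]-1-[4-(benzyloxy)-3-methoxyphenyl]-5-hydroxyheptan-3-one
Conditions: MeI (10 equiv), CaCO3 (5 equiv), MeCN–H2O 9:1, 45 °C
Reagents that add atoms: water, O
Why: Alkylative dithiane hydrolysis, in which S-methylation turns sulfur into a leaving group and water captures the thionium ion, while the carbonate buffer keeps the medium near neutral so that the β-hydroxy ketone should neither dehydrate nor undergo retro-aldol cleavage; C5 is not involved.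

Step 6
Reactants: 12 (5S)-7-[3,4-bis(benzyloxy)phenyl]-1-[4-(benzyloxy)-3-methoxyphenyl]-5-hydroxyheptan-3-one
Product: 13 (5S)-7-(3,4-dihydroxyphenyl)-5-hydroxy-1-(4-hydroxy-3-methoxyphenyl)heptan-3-one (3''-demethylhexahydrocurcumin)
Conditions: H2 (1 atm), 10% Pd/C, EtOAc–MeOH 1:1, 23 °C; filtration and concentration under argon
Reagents that add atoms: none
Why: Catalytic hydrogenolysis of three aryl benzyl ethers on sulfur-free 12, under which the aryl methyl ether, the dialkyl ketone and the secondary carbinol are inert, so C5 is untouched; exclusion of air protects the catechol.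

**Compound list**
1 | 1-(benzyloxy)-4-bromo-2-methoxybenzene | COc1cc(Br)ccc1OCc1ccccc1 | starting material
2 | prop-2-en-1-ol (allyl alcohol) | C=CCO | starting material
3 | 3-[4-(benzyloxy)-3-methoxyphenyl]propanal | COc1cc(CCC=O)ccc1OCc1ccccc1 | intermediate
4 | 2-{2-[4-(benzyloxy)-3-methoxyphenyl]ethyl}-1,3-dithiane | COc1cc(CCC2SCCCS2)ccc1OCc1ccccc1 | intermediate
5 | 1,2-bis(benzyloxy)-4-(chloromethyl)benzene (3,4-dibenzyloxybenzyl chloride) | ClCc1ccc(OCc2ccccc2)c(OCc2ccccc2)c1 | starting material
6 | [3,4-bis(benzyloxy)benzyl]magnesium chloride | Cl[Mg]Cc1ccc(OCc2ccccc2)c(OCc2ccccc2)c1 | intermediate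
7 | (R)-epichlorohydrin, (2R)-2-(chloromethyl)oxirane | ClC[C@H]1CO1 | starting material
8 | 2-{2-[4-(benzyloxy)-3-methoxyphenyl]ethyl}-2-lithio-1,3-dithiane | [Li]C1(CCc2ccc(OCc3ccccc3)c(OC)c2)SCCCS1 | intermediate
9 | lithium (2R)-1-chloro-3-(2-{2-[4-(benzyloxy)-3-methoxyphenyl]ethyl}-1,3-dithian-2-yl)propan-2-olate | ClC[C@H](O[Li])CC1(CCc2ccc(OCc3ccccc3)c(OC)c2)SCCCS1 | intermediate
10 | 2-{2-[4-(benzyloxy)-3-methoxyphenyl]ethyl}-2-{[(2R)-oxiran-2-yl]methyl}-1,3-dithiane | COc1cc(CCC2(C[C@@H]3CO3)SCCCS2)ccc1OCc1ccccc1 | intermediate
11 | (2S)-4-[3,4-bis(benzyloxy)phenyl]-1-(2-{2-[4-(benzyloxy)-3-methoxyphenyl]ethyl}-1,3-dithian-2-yl)butan-2-ol | COc1cc(CCC2(C[C@@H](O)CCc3ccc(OCc4ccccc4)c(OCc4ccccc4)c3)SCCCS2)ccc1OCc1ccccc1 | intermediate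
12 | (5S)-7-[3,4-bis(benzyloxy)phenyl]-1-[4-(benzyloxy)-3-methoxyphenyl]-5-hydroxyheptan-3-one | COc1cc(CCC(=O)C[C@@H](O)CCc2ccc(OCc3ccccc3)c(OCc3ccccc3)c2)ccc1OCc1ccccc1 | intermediate
13 | (5S)-7-(3,4-dihydroxyphenyl)-5-hydroxy-1-(4-hydroxy-3-methoxyphenyl)heptan-3-one (3''-demethylhexahydrocurcumin) | COc1cc(CCC(=O)C[C@@H](O)CCc2ccc(O)c(O)c2)ccc1O | target

**Step count**
Total: 6 steps. Longest linear sequence: 5 steps (1 → 3 → 4 → 11 → 12 → 13); step 3 is a one-step branch that joins at step 4.

**Steps most likely to fail**

Step 4. Three processes could spoil the one-flask union: partial direct displacement of chloride by the dithiane anion, which erodes enantiopurity; incomplete closure of the alkoxide to the epoxide before the Grignard is added; and halide re-opening of the epoxide by magnesium salts. The fallback reverses the bond order and isolates each stage. It sets out from 6 (with 4 as partner) and returns at 11. Copper-catalysed addition of 6 to (S)-epichlorohydrin (CuI, THF, −40 °C) attacks only the oxirane CH2 and gives the isolable chlorohydrin (2S)-4-[3,4-bis(benzyloxy)phenyl]-1-chlorobutan-2-ol F1. Sodium hydroxide closes it to (2S)-2-{2-[3,4-bis(benzyloxy)phenyl]ethyl}oxirane F2, whose optical purity can be checked before use. Lithiated dithiane 8, generated from 4 as in step 4, then opens F2 at the terminal carbon in a plain two-component dithiane–epoxide alkylation to give 11.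

Step 3. Wurtz homocoupling during magnesium insertion into the electron-rich benzylic chloride may leave too little active Grignard reagent. The fallback reverses the polarity of the catechol arm and uses 5 as the electrophile. It sets out from 5 and returns at 11. Allylmagnesium bromide displaces the benzylic chloride to give 4-[3,4-bis(benzyloxy)phenyl]but-1-ene F3. Epoxidation with mCPBA gives racemic 2-{2-[3,4-bis(benzyloxy)phenyl]ethyl}oxirane F4. Hydrolytic kinetic resolution with (salen)Co(III)–OAc and 0.55 equiv water, using the catalyst antipode that hydrolyses the (R)-epoxide (expected to be the (S,S)-catalyst), leaves the (S)-epoxide F2. F2 is opened by 8 as in the first fallback to give 11.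

Step 1. Oxidative addition of the electron-rich aryl bromide may be slow, arylation at the internal alkene carbon may compete, and the aldehyde may self-condense under the hot basic conditions. The fallback builds the C1–aryl bond by sp3–sp2 cross-coupling. It sets out from 1 and returns at 4, bypassing 3. Hydroboration of acrolein diethyl acetal with 9-BBN gives 9-(3,3-diethoxypropyl)-9-borabicyclo[3.3.1]nonane F5. B-alkyl Suzuki–Miyaura coupling of F5 with 1 (PdCl2(dppf), aq K3PO4, THF–DMF, 60 °C) gives 1-(benzyloxy)-4-(3,3-diethoxypropyl)-2-methoxybenzene F6. Transthioacetalisation of F6 with propane-1,3-dithiol and BF3·OEt2 gives 4 directly.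

**Further compounds**
F1 | step 4 | (2S)-4-[3,4-bis(benzyloxy)phenyl]-1-chlorobutan-2-ol | ClC[C@@H](O)CCc1ccc(OCc2ccccc2)c(OCc2ccccc2)c1
F2 | step 4 | (2S)-2-{2-[3,4-bis(benzyloxy)phenyl]ethyl}oxirane | C1[C@@H](O1)CCc2ccc(OCc3ccccc3)c(OCc3ccccc3)c2
F3 | step 3 | 4-[3,4-bis(benzyloxy)phenyl]but-1-ene | C=CCCc1ccc(OCc2ccccc2)c(OCc2ccccc2)c1
F4 | step 3 | rac-2-{2-[3,4-bis(benzyloxy)phenyl]ethyl}oxirane | C1C(O1)CCc2ccc(OCc3ccccc3)c(OCc3ccccc3)c2
F5 | step 1 | 9-(3,3-diethoxypropyl)-9-borabicyclo[3.3.1]nonane | CCOC(OCC)CCB1C2CCCC1CCC2
F6 | step 1 | 1-(benzyloxy)-4-(3,3-diethoxypropyl)-2-methoxybenzene | CCOC(CCc1ccc(OCc2ccccc2)c(OC)c1)OCC
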